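**Strategy.** The two heterocycles are the same kind of ring: a (2R,3R)-cis 2-phenylchroman-3-ol. Both are therefore cut at the aryl ether bonds O1–C2 (ring C) and O1′–C2′ (ring F). In the forward direction one acid treatment makes the A-ring and D-ring phenol oxygens open two cis-oxiranes at their phenyl-bearing carbons with inversion, which closes both pyrans and turns the oxirane oxygens into the C3 and C3′ hydroxyls. The substrate is an open-chain bis-epoxide in which C4 already links the two phloroglucinol rings with the final configuration; it is carried as a bis-silyl ether and the phenols are released only in the flask.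

Key step: step 12

Remarks on the chemistry (assumptions):
- Flavan locants are used for the open-chain compounds: C2 = PhCH, C3, C4 = diarylmethine carbon, primed locants for the cinnamyl-derived arm; rings A/C are the upper unit, D/F the lower unit.
- The structures of the cyclisation substrate and of its product were checked atom by atom. Both oxiranes are cis (phenyl-bearing carbon S, neighbour R), C4 is R, and inversion at C2 and C2′ gives the (2R,3R,4R)/(2′R,3′R) array of the target, so no structure needs correction.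
- The free bis-phenol bis-epoxide cannot be made by oxidising free phloroglucinol-type phenols and would not store. The storable form is the bis-triethylsilyl ether.
- The sense of induction in step 9 cannot be assigned with confidence for this tetra-ortho-substituted quinone methide. The enantiomer of the biphenol that delivers (S)-16 is fixed in a first run.
- The CIP descriptor at C4 changes with the O-substituents (S in the step 9 product, R afterwards) while the spatial arrangement stays the same.

**Step 1**
Reactants: 1 3,5-bis(benzyloxy)phenol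
Product: 2 4,6-bis(benzyloxy)-2-hydroxybenzaldehyde
Conditions: MgCl2, Et3N, (CH2O)n, MeCN, reflux
Reagents that add atoms: paraformaldehyde (as formaldehyde), C=O
Why: Magnesium-phenoxide-directed ortho-formylation (Casnati–Skattebøl) delivers the formyl group only ortho to the hydroxyl, and the two ortho positions of 1 are equivalent.

**Step 2**
Reactants: 2 4,6-bis(benzyloxy)-2-hydroxybenzaldehyde; 3 phenylacetylene
Product: 5 rac-3,5-bis(benzyloxy)-2-(1-hydroxy-3-phenylprop-2-yn-1-yl)phenol, via lithium phenylacetylide 4 (not isolated)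
Conditions: 3 (2.4 equiv), n-BuLi (2.3 equiv), THF, −78 °C; then 2, −78 → 0 °C; H2O; used crude
Reagents that add atoms: none
Why: 1,2-Addition of a lithium acetylide to the aldehyde, the first equivalent being spent on the phenol; the carbinol centre is racemic and is removed in step 3.

**Step 3**
Reactants: 5 rac-3,5-bis(benzyloxy)-2-(1-hydroxy-3-phenylprop-2-yn-1-yl)phenol
Product: 6 3,5-bis(benzyloxy)-2-(3-phenylprop-2-yn-1-yl)phenol
Conditions: Et3SiH, TFA, CH2Cl2, −40 → 0 °C
Reagents that add atoms: none
Why: Ionic hydrogenation: acid ionises the doubly activated carbinol and triethylsilane should reduce the resulting cation at the benzylic carbon, the position that restores the aromatic ring, leaving the alkyne in place.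

**Step 4**
Reactants: 6 3,5-bis(benzyloxy)-2-(3-phenylprop-2-yn-1-yl)phenol
Product: 7 3,5-bis(benzyloxy)-2-[(2Z)-3-phenylprop-2-en-1-yl]phenol
Conditions: H2 (1 atm), Lindlar catalyst, quinoline, EtOAc, rt
Reagents that add atoms: none
Why: Lindlar semihydrogenation adds hydrogen syn to the alkyne and stops at the (Z)-alkene, and aryl benzyl ethers are not cleaved over the poisoned catalyst.

**Step 5**
Reactants: 7 3,5-bis(benzyloxy)-2-[(2Z)-3-phenylprop-2-en-1-yl]phenol
Product: 8 4,6-bis(benzyloxy)-2-hydroxy-3-[(2Z)-3-phenylprop-2-en-1-yl]benzaldehyde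
Conditions: MgCl2, Et3N, (CH2O)n, THF, reflux
Reagents that add atoms: paraformaldehyde (as formaldehyde), C=O
Why: Second Casnati–Skattebøl ortho-formylation; only one position ortho to the hydroxyl is still free, so the formyl group enters at the future C8′.

**Step 6**
Reactants: 1 3,5-bis(benzyloxy)phenol
Product: 9 1,3-bis(benzyloxy)-5-(methoxymethoxy)benzene
Conditions: MOMCl, i-Pr2NEt, CH2Cl2, 0 °C → rt
Reagents that add atoms: chloromethyl methyl ether, COCCl
Why: O-Alkylation of the phenol gives an acetal that protects the future A-ring oxygen and directs ortho-metalation.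

**Step 7**
Reactants: 9 1,3-bis(benzyloxy)-5-(methoxymethoxy)benzene; 8 4,6-bis(benzyloxy)-2-hydroxy-3-[(2Z)-3-phenylprop-2-en-1-yl]benzaldehyde
Product: 11 rac-3,5-bis(benzyloxy)-2-{[2,4-bis(benzyloxy)-6-(methoxymethoxy)phenyl](hydroxy)methyl}-6-[(2Z)-3-phenylprop-2-en-1-yl]phenol, via [2,4-bis(benzyloxy)-6-(methoxymethoxy)phenyl]lithium 10 (not isolated)
Conditions: 9 (2.4 equiv), n-BuLi (2.2 equiv), THF, 0 °C; then 8, −78 → −20 °C; H2O; Et3N-washed silica
Reagents that add atoms: none
Why: Directed ortho-metalation at the site flanked by the MOM and benzyloxy oxygens, then 1,2-addition of the aryllithium to the aldehyde whose phenol the first equivalent deprotonates (which also lowers the acidity of the arm CH2); the carbinol centre is racemic and is erased in step 9.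

**Step 8**
Reactants: 3 phenylacetylene
Product: 13 [(Z)-2-phenylethenyl]boronic acid, via 2-[(Z)-2-phenylethenyl]-1,3,2-benzodioxaborole 12 (not isolated)
Conditions: catecholborane, [Rh(cod)Cl]2 (cat.), P(i-Pr)3, Et3N, cyclohexane, rt; then H2O
Reagents that add atoms: catecholborane, B1Oc2ccccc2O1; water, O
Why: Rhodium-catalysed trans-hydroboration of a terminal alkyne (through a rhodium vinylidene) gives the (Z)-alkenylboronate, and water cleaves the catechol ester to the boronic acid.

**Step 9**
Reactants: 11 rac-carbinol; 13 [(Z)-2-phenylethenyl]boronic acid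
Product: 16 3,5-bis(benzyloxy)-2-{(1S,2Z)-1-[2,4-bis(benzyloxy)-6-(methoxymethoxy)phenyl]-3-phenylprop-2-en-1-yl}-6-[(2Z)-3-phenylprop-2-en-1-yl]phenol, via diisopropyl [(Z)-2-phenylethenyl]boronate 14 (not isolated), via D-ring o-quinone methide 15 (not isolated)
Conditions: 13, i-PrOH, 4 Å MS, PhCF3, rt; then 11, 3,3′-Br2-BINOL (15 mol %, enantiomer as required for (S)-16), 25–40 °C
Reagents that add atoms: none
Why: Chiral-biphenol-catalysed alkenylboronate addition to an o-quinone methide (Petasis-type): 11 loses water to 15, which only the free D-ring phenol can form, and the biphenol-exchanged boronate bound at the quinone methide oxygen transfers the styryl group with retention of Z geometry to one face of the exocyclic carbon, setting C4 under catalyst control.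

**Step 10**
Reactants: 16 A-ring MOM ether / D-ring phenol
Product: 17 [3,5-bis(benzyloxy)-2-{(1R,2Z)-1-[2,4-bis(benzyloxy)-6-(triethylsilyloxy)phenyl]-3-phenylprop-2-en-1-yl}-6-[(2Z)-3-phenylprop-2-en-1-yl]phenoxy]triethylsilane
Conditions: TESOTf, 2,2′-bipyridyl, CH2Cl2, 0 °C → rt
Reagents that add atoms: triethylsilyl triflate, CC[Si](CC)(CC)OS(=O)(=O)C(F)(F)F
Why: Silyl triflate/2,2′-bipyridyl acetal exchange converts the aryl MOM ether directly into the aryl triethylsilyl ether and the same reagent silylates the free D-ring phenol, so both phenols are masked for the oxidation without protic acid.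

**Step 11**
Reactants: 17 bis-TES bis-(Z)-alkene
Product: 18 [3,5-bis(benzyloxy)-2-{(R)-[2,4-bis(benzyloxy)-6-(triethylsilyloxy)phenyl][(2R,3S)-3-phenyloxiran-2-yl]methyl}-6-{[(2R,3S)-3-phenyloxiran-2-yl]methyl}phenoxy]triethylsilane
Conditions: (S,S)-Jacobsen (salen)Mn(III)Cl (10 mol % per alkene), mCPBA, NMO, CH2Cl2, −78 °C
Reagents that add atoms: mCPBA, OOC(=O)c1cccc(Cl)c1
Why: Jacobsen epoxidation of two cis-disubstituted aryl alkenes: the (S,S)-catalyst, the antipode that converts indene into its (1S,2R)-oxide, should deliver oxygen to the corresponding face of each Z-styrene, setting C2, C3, C2′ and C3′ under catalyst control with the cis geometry carried over from the alkenes.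

**Step 12**
Reactants: 18 bis-TES bis-cis-epoxide
Product: 20 (2R,3R,4R)-5,7-bis(benzyloxy)-4-[(2R,3R)-5,7-bis(benzyloxy)-3-hydroxy-2-phenylchroman-8-yl]-2-phenylchroman-3-ol, via bis-phenol bis-cis-epoxide 19 (not isolated)
Conditions: TBAF/AcOH (1:1), THF, −20 → 0 °C; pH 7 wash, crude 19 taken on at once; CSA (10 mol %), CH2Cl2, −20 → 0 °C
Reagents that add atoms: none
Why: Buffered fluoride frees both phenols without forming phenoxides; CSA then activates each oxirane and the ortho phenol oxygen attacks the phenyl-bearing carbon from the face opposite the departing oxygen (O1 to C2, O1′ to C2′) in an acid-assisted SN2-like opening. The closest known reaction is the acid-mediated cyclisation of 2-(2,3-epoxy-3-arylpropyl)phenols to flavan-3-ols, here run at two sites in one flask. Ring C closes 6-endo-tet at C2 and ring F closes 6-endo-tet at C2′; the 5-exo paths at C3 and C3′ are disfavoured because the developing positive charge is better carried by the benzylic carbons. No new stereocentre is made: C2 and C2′ are inverted (S to R) under control of the oxirane configuration while C3, C3′ and C4 are untouched, so each cis-oxirane becomes a 2,3-cis chroman-3-ol. The step needs endo over exo opening, inversion over ionisation, and attack of the A-ring and not the D-ring oxygen on the upper oxirane; the unactivated phenyl groups and the weak acid should secure the first two, and the C4 configuration the third, because placing the D-ring oxygen for attack at C2 forces the A-ring aryl into the crowded sector between C2 and the oxirane oxygen, whereas the A-ring attack leaves only H-4 there.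

**Step 13**
Reactants: 20 tetra-O-benzyl dimer
Product: 21 (2R,3R,4R)-2-phenyl-4-[(2R,3R)-3,5,7-trihydroxy-2-phenylchroman-8-yl]chromane-3,5,7-triol (CNP0154953.1)
Conditions: H2 (1 atm), Pd(OH)2/C, THF–MeOH, rt
Reagents that add atoms: none
Why: Hydrogenolysis of the four aryl benzyl ethers over Pearlman's catalyst; the benzylic C2–O1 and C2′–O1′ ring bonds and the C4–C8′ bond of flavan-3-ols should persist under these neutral conditions and no stereocentre is touched.

**Compound list**

1 | 3,5-bis(benzyloxy)phenol | Oc1cc(OCc2ccccc2)cc(OCc2ccccc2)c1 | starting material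
2 | 4,6-bis(benzyloxy)-2-hydroxybenzaldehyde | O=Cc1c(O)cc(OCc2ccccc2)cc1OCc1ccccc1 | intermediate
3 | phenylacetylene | C#Cc1ccccc1 | starting material
4 | lithium phenylacetylide (not isolated) | [Li]C#Cc1ccccc1 | intermediate
5 | rac-3,5-bis(benzyloxy)-2-(1-hydroxy-3-phenylprop-2-yn-1-yl)phenol | OC(C#Cc1ccccc1)c1c(O)cc(OCc2ccccc2)cc1OCc1ccccc1 | intermediate
6 | 3,5-bis(benzyloxy)-2-(3-phenylprop-2-yn-1-yl)phenol | Oc1cc(OCc2ccccc2)cc(OCc2ccccc2)c1CC#Cc1ccccc1 | intermediate
7 | 3,5-bis(benzyloxy)-2-[(2Z)-3-phenylprop-2-en-1-yl]phenol | Oc1cc(OCc2ccccc2)cc(OCc2ccccc2)c1C/C=C\c1ccccc1 | intermediate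
8 | 4,6-bis(benzyloxy)-2-hydroxy-3-[(2Z)-3-phenylprop-2-en-1-yl]benzaldehyde | O=Cc1c(O)c(C/C=C\c2ccccc2)c(OCc2ccccc2)cc1OCc1ccccc1 | intermediate
9 | 1,3-bis(benzyloxy)-5-(methoxymethoxy)benzene | COCOc1cc(OCc2ccccc2)cc(OCc2ccccc2)c1 | intermediate
10 | [2,4-bis(benzyloxy)-6-(methoxymethoxy)phenyl]lithium (not isolated) | [Li]c1c(OCOC)cc(OCc2ccccc2)cc1OCc1ccccc1 | intermediate
11 | rac-3,5-bis(benzyloxy)-2-{[2,4-bis(benzyloxy)-6-(methoxymethoxy)phenyl](hydroxy)methyl}-6-[(2Z)-3-phenylprop-2-en-1-yl]phenol | OC(c1c(OCOC)cc(OCc2ccccc2)cc1OCc1ccccc1)c1c(O)c(C/C=C\c2ccccc2)c(OCc2ccccc2)cc1OCc1ccccc1 | intermediate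
12 | 2-[(Z)-2-phenylethenyl]-1,3,2-benzodioxaborole (not isolated) | c1ccccc1/C=C\B1Oc2ccccc2O1 | intermediate
13 | [(Z)-2-phenylethenyl]boronic acid | OB(O)/C=C\c1ccccc1 | intermediate
14 | diisopropyl [(Z)-2-phenylethenyl]boronate (not isolated) | CC(C)OB(OC(C)C)/C=C\c1ccccc1 | intermediate
15 | D-ring o-quinone methide: 6-{[2,4-bis(benzyloxy)-6-(methoxymethoxy)phenyl]methylidene}-3,5-bis(benzyloxy)-2-[(2Z)-3-phenylprop-2-en-1-yl]cyclohexa-2,4-dien-1-one (not isolated) | O=C1C(C/C=C\c2ccccc2)=C(OCc2ccccc2)C=C(OCc2ccccc2)C1=Cc1c(OCOC)cc(OCc2ccccc2)cc1OCc1ccccc1 | intermediate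
16 | 3,5-bis(benzyloxy)-2-{(1S,2Z)-1-[2,4-bis(benzyloxy)-6-(methoxymethoxy)phenyl]-3-phenylprop-2-en-1-yl}-6-[(2Z)-3-phenylprop-2-en-1-yl]phenol | c1ccccc1/C=C\[C@H](c1c(OCOC)cc(OCc2ccccc2)cc1OCc1ccccc1)c1c(O)c(C/C=C\c2ccccc2)c(OCc2ccccc2)cc1OCc1ccccc1 | intermediate
17 | [3,5-bis(benzyloxy)-2-{(1R,2Z)-1-[2,4-bis(benzyloxy)-6-(triethylsilyloxy)phenyl]-3-phenylprop-2-en-1-yl}-6-[(2Z)-3-phenylprop-2-en-1-yl]phenoxy]triethylsilane | c1ccccc1/C=C\[C@H](c1c(O[Si](CC)(CC)CC)cc(OCc2ccccc2)cc1OCc1ccccc1)c1c(O[Si](CC)(CC)CC)c(C/C=C\c2ccccc2)c(OCc2ccccc2)cc1OCc1ccccc1 | intermediate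
18 | bis-TES bis-cis-epoxide: [3,5-bis(benzyloxy)-2-{(R)-[2,4-bis(benzyloxy)-6-(triethylsilyloxy)phenyl][(2R,3S)-3-phenyloxiran-2-yl]methyl}-6-{[(2R,3S)-3-phenyloxiran-2-yl]methyl}phenoxy]triethylsilane | c1ccccc1[C@@H]3O[C@@H]3[C@H](c4c(O[Si](CC)(CC)CC)cc(OCc5ccccc5)cc4OCc5ccccc5)c4c(OCc5ccccc5)cc(OCc5ccccc5)c(C[C@H]5O[C@H]5c6ccccc6)c4O[Si](CC)(CC)CC | intermediate
19 | bis-phenol bis-cis-epoxide: 3,5-bis(benzyloxy)-2-{(R)-[2,4-bis(benzyloxy)-6-hydroxyphenyl][(2R,3S)-3-phenyloxiran-2-yl]methyl}-6-{[(2R,3S)-3-phenyloxiran-2-yl]methyl}phenol (not isolated) | c1ccccc1[C@@H]3O[C@@H]3[C@H](c4c(O)cc(OCc5ccccc5)cc4OCc5ccccc5)c4c(OCc5ccccc5)cc(OCc5ccccc5)c(C[C@H]5O[C@H]5c6ccccc6)c4O | intermediate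
20 | (2R,3R,4R)-5,7-bis(benzyloxy)-4-[(2R,3R)-5,7-bis(benzyloxy)-3-hydroxy-2-phenylchroman-8-yl]-2-phenylchroman-3-ol | c1ccccc1COc1cc(OCc3ccccc3)c2c(c1)O[C@H](c1ccccc1)[C@H](O)[C@H]2c1c(OCc3ccccc3)cc(OCc3ccccc3)c2c1O[C@H](c1ccccc1)[C@H](O)C2 | intermediate
21 | (2R,3R,4R)-2-phenyl-4-[(2R,3R)-3,5,7-trihydroxy-2-phenylchroman-8-yl]chromane-3,5,7-triol | Oc1cc(O)c2c(c1)O[C@H](c1ccccc1)[C@H](O)[C@H]2c1c(O)cc(O)c2c1O[C@H](c1ccccc1)[C@H](O)C2 | target

**Step count.** Total: 13 steps. Longest linear sequence: 11 steps (steps 1, 2, 3, 4, 5, 7, 9, 10, 11, 12, 13).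

**Steps most likely to fail**

Step 12 (key step). The D-ring oxygen may compete for the upper oxirane, 5-exo opening may intrude, or ionisation at a benzylic carbon may erode the cis relationship. The fallback takes the two closures apart and sets out from 18. One equivalent of TBAF/AcOH at −40 °C should cleave the A-ring silyl ether (one ortho substituent) ahead of the D-ring one (two ortho substituents) and give the A-ring mono-phenol bis-epoxide F1. CSA then closes ring C alone, with no second phenol free, to the ring-C chromanol oxirane silyl ether F2. A second buffered fluoride treatment frees the ring-C chromanol oxirane phenol F3, which CSA closes to ring F. The route is rejoined at 20.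

Step 9. Facial discrimination may be poor at a quinone methide whose exocyclic carbon carries a di-ortho-substituted aryl group, transfer of the Z-alkenyl group may be slow, or Z geometry may erode. The fallback gives up catalytic induction for a resolution and sets out from 11. With achiral 2,2′-biphenol in place of the chiral catalyst the same boronate addition should give the racemic triarylmethane-type phenol F4. Esterification of its phenol with (1S)-camphanic chloride (Et3N, DMAP), then separation of the diastereomers by chromatography or crystallisation, gives the (1S)-camphanate of the (S)-enantiomer F5. K2CO3/MeOH releases the phenol and the route is rejoined at 16.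

Step 11. The stepwise oxo-manganese pathway may leak to trans-epoxide through its radical intermediate, the hindered upper alkene may convert incompletely, or face selection may be mismatched next to C4. The fallback replaces it by a concerted peroxo-titanium oxygen transfer: a titanium–salalen complex with aqueous H2O2 in CH2Cl2, which is stereospecific for cis-alkenes, with the ligand antipode chosen for the same face. It sets out from 17 and rejoins the route at 18; no compound outside the list is made (F0).

**Further compounds**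

F1 | step 12 | A-ring mono-phenol bis-epoxide (D-ring oxygen still triethylsilylated) | c1ccccc1[C@@H]3O[C@@H]3[C@H](c4c(O)cc(OCc5ccccc5)cc4OCc5ccccc5)c4c(OCc5ccccc5)cc(OCc5ccccc5)c(C[C@H]5O[C@H]5c6ccccc6)c4O[Si](CC)(CC)CC
F2 | step 12 | ring-C chromanol oxirane silyl ether (upper pyran closed, lower cis-oxirane, D-ring OTES) | c1ccccc1COc1cc(OCc3ccccc3)c2c(c1)O[C@H](c1ccccc1)[C@H](O)[C@H]2c1c(OCc3ccccc3)cc(OCc3ccccc3)c(C[C@H]5O[C@H]5c6ccccc6)c1O[Si](CC)(CC)CC
F3 | step 12 | ring-C chromanol oxirane phenol (upper pyran closed, lower cis-oxirane, D-ring OH) | c1ccccc1COc1cc(OCc3ccccc3)c2c(c1)O[C@H](c1ccccc1)[C@H](O)[C@H]2c1c(OCc3ccccc3)cc(OCc3ccccc3)c(C[C@H]5O[C@H]5c6ccccc6)c1O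
F4 | step 9 | racemic triarylmethane-type phenol (rac-16) | c1ccccc1/C=C\C(c1c(OCOC)cc(OCc2ccccc2)cc1OCc1ccccc1)c1c(O)c(C/C=C\c2ccccc2)c(OCc2ccccc2)cc1OCc1ccccc1
F5 | step 9 | (1S)-camphanate of the (S)-enantiomer (ester at the D-ring oxygen) | c1ccccc1/C=C\[C@H](c1c(OCOC)cc(OCc2ccccc2)cc1OCc1ccccc1)c1c(OC(=O)[C@@]23CC[C@@](C)(C(=O)O2)C3(C)C)c(C/C=C\c2ccccc2)c(OCc2ccccc2)cc1OCc1ccccc1
F0 | step 11 | none | none
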